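**Retrosynthetic overview**
1. Target 26 ⇒ (R)-hydroxy dialdehyde 22 by enol acetylation and O-acetylation. 22 ⇒ triol 21 ⇒ epoxy diol 20 ⇒ (E)-2-alkylbut-2-ene-1,4-diol 19. The Sharpless epoxidation sets the quaternary C–O centre.
2. 19 ⇒ homoallylic Grignard 16 + 2-butyne-1,4-diol by anti-carbomagnesiation, which brings in all four head carbons at once.
3. The ring methyl and the E-trisubstituted alkene ⇒ one double Ni-catalysed methylation of 11, which carries an enol triflate and a 5-alkyl-2,3-dihydrofuran.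
4. The only ring ⇒ cyclohexanone 10 ⇒ one-carbon ring expansion of 2,2-dimethylcyclopentanone. An enantioenriched lithiated carbamate adds to the ketone, then the CMe2 carbon makes a semipinacol 1,2-shift. This step forms the six-membered ring and sets its stereocentre.
5. Carbamate 5 ⇒ 2,3-dihydrofuran + oxetane.

Assumption and abbreviations: everything named only under Conditions is bought. Cb = N,N-diisopropylcarbamoyl. R16 = (3E)-4-methyl-6-[(1S)-2,6,6-trimethylcyclohex-2-en-1-yl]hex-3-en-1-yl.

**Step 1**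
Reactants: 1 2,3-dihydrofuran; 2 oxetane
Product: 4 3-(4,5-dihydrofuran-2-yl)propan-1-ol, via 5-lithio-2,3-dihydrofuran 3 (not isolated)
Conditions: t-BuLi, THF/pentane, −78 → 0 °C; then 2, BF3·OEt2, −78 °C; aq NaHCO3
Reagents that add atoms: none
Why: α-lithiation of the cyclic enol ether followed by BF3-assisted SN2 opening of oxetane by the vinyllithium gives the three-carbon alcohol arm in one operation; no stereocentre is formed.

**Step 2**
Reactants: 4 3-(4,5-dihydrofuran-2-yl)propan-1-ol
Product: 5 3-(4,5-dihydrofuran-2-yl)propyl N,N-diisopropylcarbamate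
Conditions: NaH, i-Pr2NCOCl, THF, reflux
Reagents that add atoms: N,N-diisopropylcarbamoyl chloride CC(C)N(C(C)C)C(=O)Cl
Why: O-carbamoylation of the alkoxide under purely basic conditions leaves the acid-labile enol ether untouched and installs the directing and leaving group for step 3.

**Step 3**
Reactants: 5 3-(4,5-dihydrofuran-2-yl)propyl N,N-diisopropylcarbamate; 6 2,2-dimethylcyclopentanone
Product: 10 (S)-2-[2-(4,5-dihydrofuran-2-yl)ethyl]-3,3-dimethylcyclohexan-1-one, via lithiated carbamate 7 (not isolated), via lithium alkoxide 8 (not isolated), via aluminium alkoxide 9 (not isolated)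
Conditions: s-BuLi, (+)-sparteine, Et2O, −78 °C, 5 h; 6, −78 °C; Et2AlCl (2.5 equiv), −78 °C → rt; Rochelle salt
Reagents that add atoms: none
Why: Proposed new method: a Hoppe-type chiral carbenoid inserts a stereodefined CH(R) unit into the C(=O)–C(quaternary) bond of a ketone; (+)-sparteine-directed deprotonation gives configurationally stable (R)-7, which adds to 6 with retention; Li→AlEt2 exchange makes the alkoxide an internal Lewis acid that chelates the carbamate C=O; the electron-rich C–CMe2 bond antiperiplanar to C–OCb then migrates with inversion (semipinacol 1,2-shift, 5→6 ring expansion, the tertiary alkyl group being the better migrating group); both carbinol epimers of 8 converge on (S)-10 because the carbinol carbon becomes C=O; the closest known reaction types are the 1,2-metallate shift of lithiation–borylation (same carbenoid, same leaving group), the organoaluminium-promoted semipinacol shift of β-hydroxy mesylates and the ring enlargement of halohydrin magnesium salts.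

**Step 4**
Reactants: 10 (S)-2-[2-(4,5-dihydrofuran-2-yl)ethyl]-3,3-dimethylcyclohexan-1-one
Product: 11 (S)-6-[2-(4,5-dihydrofuran-2-yl)ethyl]-5,5-dimethylcyclohex-1-en-1-yl trifluoromethanesulfonate
Conditions: LDA, THF, −78 °C; PhNTf2, −78 → 0 °C
Reagents that add atoms: N-phenylbis(trifluoromethanesulfonimide) O=S(=O)(N(c1ccccc1)S(=O)(=O)C(F)(F)F)C(F)(F)F
Why: kinetic deprotonation occurs only at the free CH2 (the other α-H is tertiary and flanked by CMe2), so enolate O-triflation fixes the future C2=C3 alkene without touching the stereocentre.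

**Step 5**
Reactants: 11 (S)-6-[2-(4,5-dihydrofuran-2-yl)ethyl]-5,5-dimethylcyclohex-1-en-1-yl trifluoromethanesulfonate
Product: 13 (3E)-4-methyl-6-[(1S)-2,6,6-trimethylcyclohex-2-en-1-yl]hex-3-en-1-ol, via methylated dihydrofuran 12 (not isolated)
Conditions: MeMgBr (6 equiv), NiCl2(PPh3)2 (10 mol %), PhMe/Et2O, rt, then 80 °C; aq NH4Cl
Reagents that add atoms: methylmagnesium bromide C[Mg]Br
Why: a Kumada coupling of the alkenyl triflate (rt) is followed in the same flask by Wenkert-type Ni-catalysed C(sp2)–O coupling of the 5-alkyl-2,3-dihydrofuran; the second coupling goes with retention, so methyl takes the place of the ring oxygen (cis to the CH2CH2O arm) and the chain alkene is E.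

**Step 6**
Reactants: 13 (3E)-4-methyl-6-[(1S)-2,6,6-trimethylcyclohex-2-en-1-yl]hex-3-en-1-ol
Product: 14 (6S)-6-[(3E)-6-bromo-3-methylhex-3-en-1-yl]-1,5,5-trimethylcyclohex-1-ene (R16–Br)
Conditions: CBr4, PPh3, CH2Cl2, 0 °C
Reagents that add atoms: carbon tetrabromide BrC(Br)(Br)Br
Why: the Appel reaction converts the primary alcohol to the bromide under neutral conditions that leave both trisubstituted alkenes alone.

**Step 7**
Reactants: 14 R16–Br; 15 2-butyne-1,4-diol
Product: 19 (2E)-2-(R16)but-2-ene-1,4-diol, via Grignard reagent 16 (not isolated), via bis(bromomagnesium) butynediolate 17 (not isolated), via alkenylmagnesium species 18 (not isolated)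
Conditions: 14, Mg, THF, 40 °C; separately 15 (2.5 equiv), EtMgBr (2.0 equiv per diol), THF, 0 °C; combine, CuI (15 mol %), THF/PhMe, 65 °C; aq NH4Cl
Reagents that add atoms: none
Why: Cu-catalysed, alkoxide-directed anti-carbomagnesiation of a propargylic alcohol places R16 and Mg trans, so after protonation the two CH2OH groups are trans (E).

**Step 8**
Reactants: 19 (2E)-2-(R16)but-2-ene-1,4-diol
Product: 20 [(2S,3S)-3-(hydroxymethyl)-2-(R16)oxiran-2-yl]methanol
Conditions: Ti(Oi-Pr)4 (20 mol %), L-(+)-DET (24 mol %), t-BuOOH, 4 Å MS, CH2Cl2, −25 °C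
Reagents that add atoms: tert-butyl hydroperoxide CC(C)(C)OO
Why: Sharpless asymmetric epoxidation touches only the allylic-alcohol alkene; the two trans-disposed CH2OH groups direct to the same face, and L-(+)-DET gives the same sense as (2S,3S)-epoxygeraniol; this sets the quaternary C–O centre, which becomes R in the target only through a change of CIP priorities because that C–O bond is never broken again.

**Step 9**
Reactants: 20 [(2S,3S)-3-(hydroxymethyl)-2-(R16)oxiran-2-yl]methanol
Product: 21 (2R)-2-(R16)butane-1,2,4-triol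
Conditions: Red-Al, THF, 0 °C → rt
Reagents that add atoms: none
Why: hydroxyl-directed Red-Al opening of a 2,3-epoxy alcohol delivers hydride to the epoxide CH, which is also the only SN2-accessible carbon, giving the 1,3-diol with the tertiary C–O stereocentre retained.

**Step 10**
Reactants: 21 (2R)-2-(R16)butane-1,2,4-triol
Product: 22 (2R)-2-hydroxy-2-(R16)butanedial
Conditions: (COCl)2, DMSO, CH2Cl2, −78 °C; Et3N, −78 → −20 °C; used crude
Reagents that add atoms: none
Why: a double Swern oxidation converts both primary alcohols to aldehydes at once, so no lactol can form, while the tertiary alcohol and the alkenes are inert.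

**Step 11**
Reactants: 22 (2R)-2-hydroxy-2-(R16)butanedial
Product: 26 (1E,3R,6E)-3-acetoxy-3-formyl-7-methyl-9-[(1S)-2,6,6-trimethylcyclohex-2-en-1-yl]nona-1,6-dien-1-yl acetate, via TMS ether 23 (not isolated), via silyloxy enol acetate 24 (not isolated), via hydroxy enol acetate 25 (not isolated)
Conditions: TMSOTf (1.05 equiv), 2,6-lutidine, CH2Cl2, −78 °C; then Ac2O, Et3N, DMAP, 0 °C → rt; then Et3N·3HF, rt, 16 h
Reagents that add atoms: acetic anhydride CC(=O)OC(C)=O
Why: temporary O-silylation makes the β-oxygen a poor leaving group, so soft enolisation and O-acetylation of the only enolisable aldehyde gives the enol acetate (E because of the quaternary neighbour) without E1cB loss; fluoride then frees the tertiary alcohol for DMAP-catalysed (Steglich-type) acetylation once elimination is no longer possible.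

**Compound list**
1 | 2,3-dihydrofuran | C1CC=CO1 | starting material
2 | oxetane | C1COC1 | starting material
3 | 5-lithio-2,3-dihydrofuran | [Li]C1=CCCO1 | intermediate
4 | 3-(4,5-dihydrofuran-2-yl)propan-1-ol | OCCCC1=CCCO1 | intermediate
5 | 3-(4,5-dihydrofuran-2-yl)propyl N,N-diisopropylcarbamate | CC(C)N(C(C)C)C(=O)OCCCC1=CCCO1 | intermediate
6 | 2,2-dimethylcyclopentanone | CC1(C)CCCC1=O | starting material
7 | (R)-1-lithio-3-(4,5-dihydrofuran-2-yl)propyl N,N-diisopropylcarbamate ((+)-sparteine complex) | [Li][C@@H](OC(=O)N(C(C)C)C(C)C)CCC1=CCCO1 | intermediate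
8 | lithium 1-[(S)-1-(OCb)-3-(4,5-dihydrofuran-2-yl)propyl]-2,2-dimethylcyclopentan-1-olate (carbinol epimers) | [Li]OC1(CCCC1(C)C)[C@@H](OC(=O)N(C(C)C)C(C)C)CCC2=CCCO2 | intermediate
9 | diethylaluminium alkoxide corresponding to 8 | CC[Al](CC)OC1(CCCC1(C)C)[C@@H](OC(=O)N(C(C)C)C(C)C)CCC2=CCCO2 | intermediate
10 | (S)-2-[2-(4,5-dihydrofuran-2-yl)ethyl]-3,3-dimethylcyclohexan-1-one | C1CC=C(O1)CC[C@@H]2C(=O)CCCC2(C)C | intermediate
11 | (S)-6-[2-(4,5-dihydrofuran-2-yl)ethyl]-5,5-dimethylcyclohex-1-en-1-yl triflate | C1CC=C(O1)CC[C@@H]2C(OS(=O)(=O)C(F)(F)F)=CCCC2(C)C | intermediate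
12 | 5-{2-[(1S)-2,6,6-trimethylcyclohex-2-en-1-yl]ethyl}-2,3-dihydrofuran | C1CC=C(O1)CC[C@@H]2C(C)=CCCC2(C)C | intermediate
13 | (3E)-4-methyl-6-[(1S)-2,6,6-trimethylcyclohex-2-en-1-yl]hex-3-en-1-ol | OCC/C=C(\C)CC[C@@H]1C(C)=CCCC1(C)C | intermediate
14 | (6S)-6-[(3E)-6-bromo-3-methylhex-3-en-1-yl]-1,5,5-trimethylcyclohex-1-ene | BrCC/C=C(\C)CC[C@@H]1C(C)=CCCC1(C)C | intermediate
15 | 2-butyne-1,4-diol | OCC#CCO | starting material
16 | R16–MgBr | Br[Mg]CC/C=C(\C)CC[C@@H]1C(C)=CCCC1(C)C | intermediate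
17 | bis(bromomagnesium) but-2-yne-1,4-diolate | Br[Mg]OCC#CCO[Mg]Br | intermediate
18 | alkenylmagnesium bis-alkoxide from anti-addition (R16 trans to Mg) | Br[Mg]OC/C([Mg]Br)=C(/CO[Mg]Br)CC/C=C(\C)CC[C@@H]1C(C)=CCCC1(C)C | intermediate
19 | (2E)-2-(R16)but-2-ene-1,4-diol | OC/C=C(/CO)CC/C=C(\C)CC[C@@H]1C(C)=CCCC1(C)C | intermediate
20 | [(2S,3S)-3-(hydroxymethyl)-2-(R16)oxiran-2-yl]methanol | OC[C@@H]1O[C@]1(CO)CC/C=C(\C)CC[C@@H]2C(C)=CCCC2(C)C | intermediate
21 | (2R)-2-(R16)butane-1,2,4-triol | OCC[C@@](CO)(CC/C=C(\C)CC[C@@H]1C(C)=CCCC1(C)C)O | intermediate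
22 | (2R)-2-hydroxy-2-(R16)butanedial | O=CC[C@@](C=O)(CC/C=C(\C)CC[C@@H]1C(C)=CCCC1(C)C)O | intermediate
23 | (2R)-2-(R16)-2-(trimethylsilyloxy)butanedial | O=CC[C@@](C=O)(CC/C=C(\C)CC[C@@H]1C(C)=CCCC1(C)C)O[Si](C)(C)C | intermediate
24 | (1E,3R)-3-formyl-3-(trimethylsilyloxy) enol acetate bearing R16 | CC(=O)O/C=C/[C@@](C=O)(CC/C=C(\C)CC[C@@H]1C(C)=CCCC1(C)C)O[Si](C)(C)C | intermediate
25 | (1E,3R)-3-formyl-3-hydroxy enol acetate bearing R16 | CC(=O)O/C=C/[C@@](C=O)(CC/C=C(\C)CC[C@@H]1C(C)=CCCC1(C)C)O | intermediate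
26 | (1E,3R,6E)-3-acetoxy-3-formyl-7-methyl-9-[(1S)-2,6,6-trimethylcyclohex-2-en-1-yl]nona-1,6-dien-1-yl acetate | CC(=O)O/C=C/[C@@](C=O)(CC/C=C(\C)CC[C@@H]1C(C)=CCCC1(C)C)OC(C)=O | target

**Totals**
Total steps: 11. Longest linear sequence: 11 (steps 1–11).

**Three steps most likely to fail**

Step 3 is the proposed new ring expansion. The risks are:
- enolisation of the hindered ketone;
- OCb being too poor a leaving group, which would give epoxide closure or carbamoyl transfer instead;
- competing migration of the ring CH2;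
- Lewis acid damage to the enol ether.

The fallback uses known chemistry and sets out from 5 and 6. The same lithiation and addition is run, but adduct 8 is quenched with NH4Cl to isolate the β-hydroxy carbamate F1. LiAlH4 in refluxing THF removes the carbamoyl group to give the 1,2-diol F2. MsCl/Et3N sulfonylates only the secondary hydroxyl, giving the hydroxy mesylate F3. Et3Al (CH2Cl2, −78 °C) or KOt-Bu then triggers the established stereoinvertive hydroxy-mesylate semipinacol ring expansion. This fallback rejoins the route at 10.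

Step 7 is the carbomagnesiation with a valuable Grignard reagent. The risks are sluggish addition, alkylcopper decomposition and homocoupling. The fallback sets out from 14 and 15.
- Red-Al trans-hydroalumination of 15 followed by I2 gives (Z)-2-iodobut-2-ene-1,4-diol F4.
- TBSCl/imidazole converts F4 into the bis-silyl ether F5.
- Bromide 14 is turned with Zn/LiCl into the alkylzinc bromide F6.
- Pd(dppf)Cl2-catalysed Negishi sp3–sp2 coupling of F6 with F5 proceeds with retention and gives the bis-TBS ether F7.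
- TBAF releases the diol, and the fallback rejoins the route at 19.

Step 11 is the one-flask masking, enol acetylation and acetylation. The risks are E1cB loss of the β-oxygen, retro-aldol cleavage and incomplete acetylation of the hindered alcohol. The fallback sets out from 21 and makes the enol acetate while the C–O centre is locked in a ring.
- 2,2-Dimethoxypropane/PPTS gives the 1,2-acetonide alcohol F8.
- Dess–Martin oxidation gives the aldehyde F9.
- Ac2O/Et3N/DMAP gives the (E)-enol acetate acetonide F10.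
- 80 % aq AcOH at 40 °C gives the diol enol acetate F11.
- Parikh–Doering oxidation of the primary alcohol rejoins the route at 25.
- 25 is acetylated with Ac2O/DMAP to 26, as in the last stage of step 11.

**Further compounds**
F1 | step 3 | (S)-3-(4,5-dihydrofuran-2-yl)-1-(1-hydroxy-2,2-dimethylcyclopentyl)propyl N,N-diisopropylcarbamate | OC1(CCCC1(C)C)[C@@H](OC(=O)N(C(C)C)C(C)C)CCC2=CCCO2
F2 | step 3 | 1-[(S)-3-(4,5-dihydrofuran-2-yl)-1-hydroxypropyl]-2,2-dimethylcyclopentan-1-ol | OC1(CCCC1(C)C)[C@@H](O)CCC2=CCCO2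
F3 | step 3 | (S)-3-(4,5-dihydrofuran-2-yl)-1-(1-hydroxy-2,2-dimethylcyclopentyl)propyl methanesulfonate | OC1(CCCC1(C)C)[C@@H](OS(C)(=O)=O)CCC2=CCCO2
F4 | step 7 | (Z)-2-iodobut-2-ene-1,4-diol | OC/C=C(I)/CO
F5 | step 7 | (Z)-1,4-bis(tert-butyldimethylsilyloxy)-2-iodobut-2-ene | CC(C)(C)[Si](C)(C)OC/C=C(I)/CO[Si](C)(C)C(C)(C)C
F6 | step 7 | R16–ZnBr | Br[Zn]CC/C=C(\C)CC[C@@H]1C(C)=CCCC1(C)C
F7 | step 7 | (E)-1,4-bis(tert-butyldimethylsilyloxy)-2-(R16)but-2-ene | CC(C)(C)[Si](C)(C)OC/C=C(/CO[Si](C)(C)C(C)(C)C)CC/C=C(\C)CC[C@@H]1C(C)=CCCC1(C)C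
F8 | step 11 | 2-[(4R)-2,2-dimethyl-4-(R16)-1,3-dioxolan-4-yl]ethan-1-ol | OCC[C@]1(CC/C=C(\C)CC[C@@H]2C(C)=CCCC2(C)C)COC(C)(C)O1
F9 | step 11 | 2-[(4R)-2,2-dimethyl-4-(R16)-1,3-dioxolan-4-yl]acetaldehyde | O=CC[C@]1(CC/C=C(\C)CC[C@@H]2C(C)=CCCC2(C)C)COC(C)(C)O1
F10 | step 11 | (E)-2-[(4R)-2,2-dimethyl-4-(R16)-1,3-dioxolan-4-yl]ethenyl acetate | CC(=O)O/C=C/[C@]1(CC/C=C(\C)CC[C@@H]2C(C)=CCCC2(C)C)COC(C)(C)O1
F11 | step 11 | (1E,3R)-3-hydroxy-3-(hydroxymethyl) enol acetate bearing R16 | CC(=O)O/C=C/[C@@](CO)(CC/C=C(\C)CC[C@@H]1C(C)=CCCC1(C)C)O
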